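**Retrosynthetic overview**
- Target 17 ← hydrogenolysis of the 3'-benzyl ether of trisulfate 16 ← sulfation at O3, O7 and O4' of 3'-O-benzylquercetin 15, whose chelated 5-OH stays free.
- 15 ← acid cleavage of the MOM (O3, O4') and PMB (O5, O7) ethers of 14 ← twofold fluoride-for-alkoxide exchange at C5 and C7 of difluoroflavonol ether 11.
- Ring C is the only ring made (rings A and B are bought): the O1–C8a bond is formed by intramolecular SNAr of the enolate of diketone 10 on an ortho C–F carbon. The feature used is that C5, C7 and C8a of ring A all lie ortho or para to C4a, the carbon that carries the C4 carbonyl, so all three ring A oxygens can arrive as nucleophiles on a 2,4,6-trifluorobenzoyl unit.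
- 10 ← C-acylation (C3–C4 bond) of α-(methoxymethoxy) ketone 8 with 2,4,6-trifluorobenzoyl chloride 9; 8 ← 3,4-dihydroxyacetophenone 1 by 4-O-MOM, 3-O-benzyl, Rubottom oxidation and O-MOM capping.

Key step: step 7

Assumption: the sulfate monoesters 16 and 17 are drawn as free acids, as the target is; they should form and be purified as triethylammonium salts, and the acid form is released by cold passage over a sulfonic acid resin in its proton form. The target has no stereocentre; 5 and 10 are racemic and lose their stereocentres in the next event.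

**Route**

Step 1
Reactants: 1 3,4-dihydroxyacetophenone
Product: 2 1-[3-hydroxy-4-(methoxymethoxy)phenyl]ethan-1-one
Conditions: MOMCl (1.05 equiv), K2CO3 (1.1 equiv), acetone, 0 °C to rt
Reagents that add atoms: chloromethyl methyl ether (MOMCl), COCCl
Why: Williamson-type O-alkylation under weak base, in which the 4-OH para to the acetyl group is the more acidic phenol and is ionised first, so one equivalent of MOMCl should cap O4 and leave O3 free.

Step 2
Reactants: 2 1-[3-hydroxy-4-(methoxymethoxy)phenyl]ethan-1-one
Product: 3 1-[3-(benzyloxy)-4-(methoxymethoxy)phenyl]ethan-1-one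
Conditions: BnBr (1.2 equiv), K2CO3, DMF, rt
Reagents that add atoms: benzyl bromide, BrCc1ccccc1
Why: Williamson ether synthesis on the only remaining phenol; the MOM acetal and the methyl ketone are inert to K2CO3 and benzyl bromide at room temperature.

Step 3
Reactants: 3 1-[3-(benzyloxy)-4-(methoxymethoxy)phenyl]ethan-1-one
Product: 4 ({1-[3-(benzyloxy)-4-(methoxymethoxy)phenyl]ethenyl}oxy)trimethylsilane
Conditions: LiN(SiMe3)2 (1.1 equiv), THF, −78 °C; TMSCl (1.2 equiv), −78 to 0 °C; non-aqueous work-up (pentane, filtration)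
Reagents that add atoms: chlorotrimethylsilane (TMSCl), C[Si](C)(C)Cl
Why: silyl enol ether formation by deprotonation of the single enolisable position and O-silylation of the lithium enolate; TMSCl is chosen over a silyl triflate so that the aryl MOM acetal is not attacked.

Step 4
Reactants: 4 ({1-[3-(benzyloxy)-4-(methoxymethoxy)phenyl]ethenyl}oxy)trimethylsilane
Product: 7 1-[3-(benzyloxy)-4-(methoxymethoxy)phenyl]-2-hydroxyethan-1-one, via silyloxy epoxide 5 (not isolated), via silyloxy ketone 6 (not isolated)
Conditions: mCPBA (1.1 equiv), CH2Cl2, −15 to 0 °C; then citric acid (cat.), MeOH/H2O, rt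
Reagents that add atoms: 3-chloroperoxybenzoic acid (mCPBA), OOC(=O)c1cccc(Cl)c1
Why: Rubottom oxidation, in which the electron-rich enol ether is epoxidised much faster than the aryl ketone can undergo Baeyer–Villiger reaction, the epoxide opens with 1,4-silyl shift to the α-silyloxy ketone, and mild acid hydrolysis frees the primary ketol without touching the aryl MOM ether.

Step 5
Reactants: 7 1-[3-(benzyloxy)-4-(methoxymethoxy)phenyl]-2-hydroxyethan-1-one
Product: 8 1-[3-(benzyloxy)-4-(methoxymethoxy)phenyl]-2-(methoxymethoxy)ethan-1-one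
Conditions: MOMCl (1.5 equiv), i-Pr2NEt (2 equiv), CH2Cl2, 0 °C to rt
Reagents that add atoms: chloromethyl methyl ether (MOMCl), COCCl
Why: acetal formation (MOM protection) of a primary alcohol with an amine base too weak to enolise the ketone, giving a base-stable, acid-labile cap on the future O3.

Step 6
Reactants: 8 1-[3-(benzyloxy)-4-(methoxymethoxy)phenyl]-2-(methoxymethoxy)ethan-1-one; 9 2,4,6-trifluorobenzoyl chloride
Product: 10 1-[3-(benzyloxy)-4-(methoxymethoxy)phenyl]-2-(methoxymethoxy)-3-(2,4,6-trifluorophenyl)propane-1,3-dione (racemic)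
Conditions: LiN(SiMe3)2 (2.2 equiv), THF, −78 °C; 9 (1.05 equiv), −78 to −40 °C; AcOH quench at −78 °C
Reagents that add atoms: 2,4,6-trifluorobenzoyl chloride (compound 9), O=C(Cl)c1c(F)cc(F)cc1F
Why: Claisen-type C-acylation of a chelated lithium ketone enolate by an acid chloride, in which the second equivalent of base stores the more acidic diketone as its lithium enolate and so prevents proton exchange and double acylation, the acyl chloride carbon is far more electrophilic than the C–F carbons at −78 °C, and the new stereocentre at C2 is racemic and disappears in step 7.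

Step 7
Reactants: 10 1-[3-(benzyloxy)-4-(methoxymethoxy)phenyl]-2-(methoxymethoxy)-3-(2,4,6-trifluorophenyl)propane-1,3-dione
Product: 11 2-[3-(benzyloxy)-4-(methoxymethoxy)phenyl]-5,7-difluoro-3-(methoxymethoxy)-4H-chromen-4-one
Conditions: K2CO3 (2 equiv), dry DMF (0.05 M), rt to 60 °C
Reagents that add atoms: none
Why: K2CO3 converts 10 into its enolate, whose oxygen on the ring B carbonyl adds to an ortho C–F carbon of the trifluorophenyl ring to give a Meisenheimer anion delocalised into the C4 carbonyl, and loss of fluoride forms the O1–C8a bond (intramolecular SNAr, addition–elimination). The closest known reaction type is the base-induced cyclisation of 1-(2-fluoroaryl)-1,3-diketones to flavones and chromones. Ring C closes as a six-membered ring by oxygen attack on an sp2 carbon whose C8a=C4a bond lies inside the new ring, a favoured 6-endo-trig-type conjugate addition followed by elimination. No stereocentre is formed, and the one at C2 of 10 becomes the sp2 carbon C3. The step needs O- over C-attack and ortho over para displacement: the central carbon cannot reach the ring, only an ortho C–F carbon lies within a six-membered transition state, the two ortho fluorines are equivalent, and dry, dilute conditions without an external nucleophile should leave the para fluorine in place.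

Step 8
Reactants: 11 2-[3-(benzyloxy)-4-(methoxymethoxy)phenyl]-5,7-difluoro-3-(methoxymethoxy)-4H-chromen-4-one; 12 4-methoxybenzyl alcohol
Product: 14 2-[3-(benzyloxy)-4-(methoxymethoxy)phenyl]-5,7-bis[(4-methoxyphenyl)methoxy]-3-(methoxymethoxy)-4H-chromen-4-one, via 7-PMB-oxy 5-fluoro monoether 13 (not isolated)
Conditions: 12 (3 equiv), NaH (3 equiv), DMF, 0 °C to 50 °C
Reagents that add atoms: 4-methoxybenzyl alcohol (compound 12), COc1ccc(CO)cc1
Why: twofold intermolecular SNAr in which the C4 carbonyl activates C7 (para, expected to react first) and C5 (ortho) for addition–elimination by the sodium alkoxide, as known for alkoxide displacement of fluoride in fluorochromones; the MOM and benzyl ethers are base-stable and the fully substituted C2 and C3 resist conjugate attack.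

Step 9
Reactants: 14 2-[3-(benzyloxy)-4-(methoxymethoxy)phenyl]-5,7-bis[(4-methoxyphenyl)methoxy]-3-(methoxymethoxy)-4H-chromen-4-one
Product: 15 2-[3-(benzyloxy)-4-hydroxyphenyl]-3,5,7-trihydroxy-4H-chromen-4-one (3'-O-benzylquercetin)
Conditions: 20% TFA in CH2Cl2, anisole (20 equiv), 0 °C to rt; aqueous NaHCO3 work-up
Reagents that add atoms: none
Why: acid-induced SN1 cleavage of the two PMB aryl ethers and acidolysis of the two MOM acetals, with anisole trapping the 4-methoxybenzyl cation so that C6 and C8 of ring A are not alkylated, while the unactivated 3'-benzyl ether should survive dilute TFA over the short reaction time.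

Step 10
Reactants: 15 2-[3-(benzyloxy)-4-hydroxyphenyl]-3,5,7-trihydroxy-4H-chromen-4-one
Product: 16 2-[3-(benzyloxy)-4-(sulfooxy)phenyl]-5-hydroxy-4-oxo-4H-chromene-3,7-diyl bis(hydrogen sulfate) (handled as its tris(triethylammonium) salt)
Conditions: SO3·NMe3 (12 equiv), Et3N, DMF, 40 °C; size-exclusion chromatography
Reagents that add atoms: sulfur trioxide–trimethylamine complex, C[N+](C)(C)S(=O)(=O)[O-]
Why: O-sulfation by an amine–sulfur trioxide complex, in which the 5-OH is held in a strong hydrogen bond to the C4 carbonyl and is the least nucleophilic hydroxyl, so excess reagent should sulfate O3, O7 and O4' and leave O5 free, while O3' is blocked as its benzyl ether.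

Step 11
Reactants: 16 2-[3-(benzyloxy)-4-(sulfooxy)phenyl]-5-hydroxy-4-oxo-4H-chromene-3,7-diyl bis(hydrogen sulfate)
Product: 17 quercetin 3,4',7-tris(hydrogen sulfate) (target)
Conditions: H2 (1 atm), Pd/C (10% Pd on carbon), MeOH/H2O, rt; then sulfonic acid resin (proton form), H2O, 0 °C, freeze-drying
Reagents that add atoms: none
Why: catalytic hydrogenolysis of a benzyl aryl ether, to which aryl sulfate monoester salts and the flavonol C2=C3 bond are inert at room temperature and atmospheric pressure.

**Compound list**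
1 | 3,4-dihydroxyacetophenone | CC(=O)c1ccc(O)c(O)c1 | starting material
2 | 1-[3-hydroxy-4-(methoxymethoxy)phenyl]ethan-1-one | CC(=O)c1ccc(OCOC)c(O)c1 | intermediate
3 | 1-[3-(benzyloxy)-4-(methoxymethoxy)phenyl]ethan-1-one | CC(=O)c1ccc(OCOC)c(OCc2ccccc2)c1 | intermediate
4 | ({1-[3-(benzyloxy)-4-(methoxymethoxy)phenyl]ethenyl}oxy)trimethylsilane | C=C(O[Si](C)(C)C)c1ccc(OCOC)c(OCc2ccccc2)c1 | intermediate
5 | {2-[3-(benzyloxy)-4-(methoxymethoxy)phenyl]oxiran-2-yl}oxy(trimethyl)silane (racemic, not isolated) | C[Si](C)(C)OC1(CO1)c1ccc(OCOC)c(OCc2ccccc2)c1 | intermediate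
6 | 1-[3-(benzyloxy)-4-(methoxymethoxy)phenyl]-2-[(trimethylsilyl)oxy]ethan-1-one (not isolated) | C[Si](C)(C)OCC(=O)c1ccc(OCOC)c(OCc2ccccc2)c1 | intermediate
7 | 1-[3-(benzyloxy)-4-(methoxymethoxy)phenyl]-2-hydroxyethan-1-one | OCC(=O)c1ccc(OCOC)c(OCc2ccccc2)c1 | intermediate
8 | 1-[3-(benzyloxy)-4-(methoxymethoxy)phenyl]-2-(methoxymethoxy)ethan-1-one | COCOCC(=O)c1ccc(OCOC)c(OCc2ccccc2)c1 | intermediate
9 | 2,4,6-trifluorobenzoyl chloride | O=C(Cl)c1c(F)cc(F)cc1F | starting material
10 | 1-[3-(benzyloxy)-4-(methoxymethoxy)phenyl]-2-(methoxymethoxy)-3-(2,4,6-trifluorophenyl)propane-1,3-dione (racemic) | COCOC(C(=O)c1c(F)cc(F)cc1F)C(=O)c1ccc(OCOC)c(OCc2ccccc2)c1 | intermediate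
11 | 2-[3-(benzyloxy)-4-(methoxymethoxy)phenyl]-5,7-difluoro-3-(methoxymethoxy)-4H-chromen-4-one | O=c1c(OCOC)c(-c2ccc(OCOC)c(OCc3ccccc3)c2)oc2cc(F)cc(F)c12 | intermediate
12 | 4-methoxybenzyl alcohol | COc1ccc(CO)cc1 | starting material
13 | 2-[3-(benzyloxy)-4-(methoxymethoxy)phenyl]-5-fluoro-7-[(4-methoxyphenyl)methoxy]-3-(methoxymethoxy)-4H-chromen-4-one (not isolated) | O=c1c(OCOC)c(-c2ccc(OCOC)c(OCc3ccccc3)c2)oc2cc(OCc3ccc(OC)cc3)cc(F)c12 | intermediate
14 | 2-[3-(benzyloxy)-4-(methoxymethoxy)phenyl]-5,7-bis[(4-methoxyphenyl)methoxy]-3-(methoxymethoxy)-4H-chromen-4-one | O=c1c(OCOC)c(-c2ccc(OCOC)c(OCc3ccccc3)c2)oc2cc(OCc3ccc(OC)cc3)cc(OCc3ccc(OC)cc3)c12 | intermediate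
15 | 2-[3-(benzyloxy)-4-hydroxyphenyl]-3,5,7-trihydroxy-4H-chromen-4-one (3'-O-benzylquercetin) | O=c1c(O)c(-c2ccc(O)c(OCc3ccccc3)c2)oc2cc(O)cc(O)c12 | intermediate
16 | 2-[3-(benzyloxy)-4-(sulfooxy)phenyl]-5-hydroxy-4-oxo-4H-chromene-3,7-diyl bis(hydrogen sulfate) | O=c1c(OS(=O)(=O)O)c(-c2ccc(OS(=O)(=O)O)c(OCc3ccccc3)c2)oc2cc(OS(=O)(=O)O)cc(O)c12 | intermediate
17 | quercetin 3,4',7-tris(hydrogen sulfate) | O=c1c(OS(=O)(=O)O)c(-c2ccc(OS(=O)(=O)O)c(O)c2)oc2cc(OS(=O)(=O)O)cc(O)c12 | target

**Step count**
Total step count: 11. Longest linear sequence: 11 steps (1 to 17); 9 and 12 are purchased.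

**Steps most likely to fail**

Step 7 (key step). The 2-alkoxy diketone is hindered and only partly enolised, so ring closure may be slow. Carbonate or traces of hydroxide could then cleave the diketone by retro-Claisen attack, or the enolate of one molecule could displace the para fluoride of another. Fallback, setting out from 3 and 9 and coming back at 11: the C3 oxygen is introduced after ring C is closed. The lithium enolate of 3 (LiN(SiMe3)2, THF, −78 °C) is acylated with 9 to the unsubstituted, fully enolised diketone 1-[3-(benzyloxy)-4-(methoxymethoxy)phenyl]-3-(2,4,6-trifluorophenyl)propane-1,3-dione F1. With K2CO3 in DMF this should cyclise as the parent case of this flavone synthesis to 2-[3-(benzyloxy)-4-(methoxymethoxy)phenyl]-5,7-difluoro-4H-chromen-4-one F2. Dimethyldioxirane in acetone/CH2Cl2 at 0 °C should epoxidise the C2=C3 bond to the racemic 2,3-epoxyflavanone F3, and a trace of TsOH should open it to 2-[3-(benzyloxy)-4-(methoxymethoxy)phenyl]-5,7-difluoro-3-hydroxy-4H-chromen-4-one F4. MOMCl and i-Pr2NEt in CH2Cl2 then give 11.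

Step 6. Acylation may occur at the enolate oxygen instead of carbon, giving an enol ester, or proton transfer between product and enolate may lead to double acylation. Fallback, setting out from 8 and coming back at 10: the C3–C4 bond is made by an aldol addition and the oxidation level is adjusted afterwards. The lithium enolate of 8 (LiN(SiMe3)2, THF, −78 °C) is added to 2,4,6-trifluorobenzaldehyde to give 1-[3-(benzyloxy)-4-(methoxymethoxy)phenyl]-3-hydroxy-2-(methoxymethoxy)-3-(2,4,6-trifluorophenyl)propan-1-one F5 as a mixture of racemic diastereomers. Dess–Martin periodinane in CH2Cl2 should oxidise this to 10; the diastereomer mixture is of no consequence.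

Step 10. Sulfation may stop short at the hindered, hydrogen-bonded O3, or slowly go on to O5 under forcing conditions, giving mixtures of highly charged regioisomers that are hard to separate. Fallback, setting out from 15 and coming back at 17: the sulfates are introduced as neutral, chromatographable diesters. Treating 15 with 2,2,2-trichloroethyl chlorosulfate (3.3 equiv), Et3N and DMAP in THF at 0 °C should give 3'-O-benzylquercetin 3,7,4'-tris(2,2,2-trichloroethyl sulfate) F6, which can be purified on silica gel. Pd/C with HCO2NH4 in MeOH should then cleave the three trichloroethyl esters by reductive β-elimination and the benzyl ether by transfer hydrogenolysis in one operation, giving 17 as its ammonium salt.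

**Further compounds**
F1 | step 7 | 1-[3-(benzyloxy)-4-(methoxymethoxy)phenyl]-3-(2,4,6-trifluorophenyl)propane-1,3-dione | O=C(CC(=O)c1c(F)cc(F)cc1F)c1ccc(OCOC)c(OCc2ccccc2)c1
F2 | step 7 | 2-[3-(benzyloxy)-4-(methoxymethoxy)phenyl]-5,7-difluoro-4H-chromen-4-one | O=c1cc(-c2ccc(OCOC)c(OCc3ccccc3)c2)oc2cc(F)cc(F)c12
F3 | step 7 | 2-[3-(benzyloxy)-4-(methoxymethoxy)phenyl]-5,7-difluoro-2,3-epoxy-2,3-dihydro-4H-chromen-4-one (racemic) | O=C1c2c(F)cc(F)cc2OC2(c3ccc(OCOC)c(OCc4ccccc4)c3)OC12
F4 | step 7 | 2-[3-(benzyloxy)-4-(methoxymethoxy)phenyl]-5,7-difluoro-3-hydroxy-4H-chromen-4-one | O=c1c(O)c(-c2ccc(OCOC)c(OCc3ccccc3)c2)oc2cc(F)cc(F)c12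
F5 | step 6 | 1-[3-(benzyloxy)-4-(methoxymethoxy)phenyl]-3-hydroxy-2-(methoxymethoxy)-3-(2,4,6-trifluorophenyl)propan-1-one (mixture of racemic diastereomers) | COCOC(C(O)c1c(F)cc(F)cc1F)C(=O)c1ccc(OCOC)c(OCc2ccccc2)c1
F6 | step 10 | 3'-O-benzylquercetin 3,7,4'-tris(2,2,2-trichloroethyl sulfate) | O=c1c(OS(=O)(=O)OCC(Cl)(Cl)Cl)c(-c2ccc(OS(=O)(=O)OCC(Cl)(Cl)Cl)c(OCc3ccccc3)c2)oc2cc(OS(=O)(=O)OCC(Cl)(Cl)Cl)cc(O)c12
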